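## Structural features

The target is a diarylmethane with no stereocenter. A 3-methylisocoumarin (benzenoid ring B fused to the pyranone ring C) is joined through one CH2 group from C5 to C1' of a tetrasubstituted benzene, ring A. Ring B carries OH at C6 and OMe at C8; ring A carries CH2OMe at C2', OH at C4' and OMe at C6'. The bridging carbon is flanked by four ortho positions (C4a with the peri C4–H, C6–O, C2'–CH2OMe, C6'–OMe), so any bond formation or redox change at that carbon is hindered. The fragile groups are the enol lactone of ring C (hydroxide, alkoxides, amines, organometallics, strong hydride donors), the benzylic methyl ether, and two free phenols on electron-rich rings. The real difficulty is twofold: one carbon substituent must go to C5 and not C7 of ring B, and ring A needs a 1,2,3,5 pattern with two adjacent, different carbon branches and two differentiated oxygens (OH para and OMe ortho to the bridge). The key step uses exactly this ring A pattern: C1' and C2' with their branches are the two carbons of an ynone, and C3'–C6' with both oxygens come from a 1,1-dialkoxy-3-silyloxy diene. The ketone that activates the alkyne is the later CH2 bridge.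

## Logic of the disconnections

**23 ⇒ 19 (via 22, 21, 20).** No skeletal bond is cut; the two C–H bonds of the bridge are traced back to a C=O. The reason is that a carbonyl at this carbon is what turns the alkyne of the key step into a dienophile, and an ortho-hydroxyaryl ketone can be taken to CH2 by hydride under mild basic conditions. The demand on the forward step is that hydride reaches a very hindered ketone without touching the lactone, and that both phenols are carbonated so that ring A does not become an unreactive phenoxide-conjugated ketone.

**19 ⇒ 18.** The O–Si bond at C6 is cut. The silyl ether must be present up to the cycloaddition, because a free ortho-hydroxyaryl ynone would add its phenol to the triple bond. The forward step must free the phenol without strong base, which would endanger the lactone.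

**18 ⇒ 13 + 15 (via 17, 16).** The bonds C6'–C1' and C3'–C2' are cut. This removes ring A completely: it is reduced to a four-carbon diene and a two-carbon alkyne, and all four substituents of ring A are placed by the orientation of the cycloaddition, not by aromatic substitution. The forward step must be regioselective, must aromatise by loss of methanol, and must leave the C6 silyl ether in place.

**13 ⇒ 12 ⇒ 9 + 10 (via 11).** The bond between the future bridging carbon and the alkyne carbon is cut, after adjusting the ketone to the alcohol. This splits off the whole four-carbon chain as a terminal alkyne. The acetylide must take the aldehyde and spare the lactone; the oxidation must be neutral.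

**9 ⇒ 8 ⇒ 7.** The O–Si bond and then the C5–CHO bond are cut. The free C6 phenol is the handle that directs a one-carbon electrophile to its ortho position. The forward step must prefer C5 over C7.

**7 ⇒ 5 (via 6) ⇒ 3 (via 4).** The lactone bond C1–O2 and the C4–C3 bond are cut. Ring C is thereby reduced to an ester and an ortho methyl group, which is the classical toluate pattern for lateral metalation. The base must deprotonate the methyl group without self-condensation of the ester, and one acid treatment must both remove the acetal and close the lactone.

**3 ⇒ 2 ⇒ 1.** Two O–C bonds are cut. The two phenols of 1 differ because the C2 hydroxyl is hydrogen-bonded to the ester, so the C4 oxygen (future C6–OH) can be masked first and the C2 oxygen (future C8–OMe) methylated second. The first alkylation must stop at the mono-ether.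

**15 ⇒ 14.** The O–Si bond is cut; the diene is the silyl enol ether of a methyl ketone with only one enolisable position. The forward step needs anhydrous handling.

## Other disconnections considered

**Alternative 1:** The cut runs through the two carbon branches of ring B, C4a–C4 and C8a–C1, so that ring B becomes an aryne across C4a/C8a and both branches come from dimethyl malonate A2. In the forward key step a fluoride source unmasks the aryne from the ortho-silylaryl triflate A1. The malonate carbanion adds at C4a, the aryl anion at C8a attacks an ester carbonyl, and the strained intermediate opens to the homophthalate A3 (net insertion into a C–C bond, no ring closed).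
- In favour: both ortho branches arrive in one mild operation, and the C8 methoxy group polarises the aryne in the desired sense. The bridge is already CH2, so no hindered ketone has to be reduced; on this point the alternative is better than the chosen plan.
- Against: A1 is a benzene with five different substituents, and its assembly contains the same C5 problem plus the placement of silyl and triflate groups. C4a is flanked by the bulky benzyl group, so sterics oppose the electronic preference. A3 still lacks C3 and its methyl group, so acylation, decarboxylation, lactonisation and two acetal cleavages follow.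
- Comparison: in structure, this alternative builds neither ring, while the chosen plan constructs ring A with its substituents in place. In mechanism, both rely on polarisation for regiocontrol, which is equal in kind; in the chosen plan polarisation and sterics point the same way. In step economy, A1 alone should cost about as many steps as the whole front half of the chosen route, so the alternative is longer.

**Alternative 2:** The cut is the C4a–C8a bond of ring B, which unravels the arene into the polycarbonyl chain A4 (racemic and enolisable at the benzyl-bearing carbon). In the forward key step an amine base triggers vinylogous aldol attack of the dioxinone α-carbon (future C8a) on the C4a ketone; acid then dehydrates the aldol and aromatises ring B to the benzodioxinone A5.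
- In favour: every substituent position on ring B is fixed by the chain, so the C5 versus C7 question does not arise, and the bridge is CH2 from the start; on both points the alternative is better than the chosen plan. The C8 oxygen is differentiated from the C6 hydroxyl, which is equal to the chosen plan.
- Against: A4 requires C-benzylation of a sensitive polycarbonyl chain at the carbon between two ketones, with O-alkylation, double alkylation and premature cyclisation as competitors. In A5 the oxygens are differentiated in the wrong sense for 23: C6–OH is free and C8–O is masked. The C6 phenol must therefore be protected, the dioxinone opened, the C8 phenol methylated, the ketal removed, the lactone closed and two groups taken off. Ring A must still be made separately by substitution chemistry.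
- Comparison: mechanistically the aldol aromatisation is well founded and mild. Structurally it solves ring B but not ring A, the reverse of the chosen plan. In step economy it is clearly longer after its key step.

**Alternative 3:** The cut is C4a–C5 and C6–C7 of ring B. Ring C stays intact inside the bis-pyrone A6, and C5, C6, the bridge and ring A sit in the siloxyalkyne A7. In the forward key step, heating A6 with A7 should give an inverse-demand [4+2] adduct on the methoxy-bearing pyranone ring; loss of CO2 closes ring B and gives A8, and one desilylation gives 23.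
- In favour: it is the most convergent plan, with the bridge already CH2 and one step after the key step; in endgame length and in avoiding redox chemistry at the bridge it is better than the chosen plan. Regiocontrol by matched polarisation (the nucleophilic alkyne carbon to the oxygen-bearing pyranone terminus) is equal in quality.
- Against: the C4a–C5 bond would join a ring-fusion carbon to an alkyne carbon carrying a doubly ortho-substituted benzyl group. A6 contains two 2-pyranone rings that could each act as the diene. The methoxy group makes the reacting pyranone less electron-poor. Cycloadditions of this type usually need temperatures at which siloxyalkynes rearrange to silylketenes. A7 presupposes ring A and needs several further steps of homologation.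
- Comparison: if its key step worked the route would be shorter, but the risk is concentrated in one thermally demanding step with little close analogy. The chosen plan spreads smaller risks over steps of known type and builds ring A instead of presupposing it.

Key step: step 10

Remark: the atom mapping of 13 + 15 → 18 onto ring A of 23 was verified and no structure needed correction; 12 is racemic and its stereocenter disappears in step 8.

## Route

Step 1
Reactants: 1 methyl 2,4-dihydroxy-6-methylbenzoate (methyl orsellinate)
Product: 2 methyl 2-hydroxy-4-(methoxymethoxy)-6-methylbenzoate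
Conditions: MOMCl, iPr2NEt, CH2Cl2, 0 °C → 25 °C
Reagents that add atoms: chloromethyl methyl ether, COCCl
Why: Williamson-type O-alkylation of the more acidic, non-chelated C4 phenol; the C2 phenol is hydrogen-bonded to the ester carbonyl and should react much more slowly, so one equivalent of the chloride should stop at the mono-ether.

Step 2
Reactants: 2 methyl 2-hydroxy-4-(methoxymethoxy)-6-methylbenzoate
Product: 3 methyl 2-methoxy-4-(methoxymethoxy)-6-methylbenzoate
Conditions: MeI, K2CO3, DMF, 40 °C
Reagents that add atoms: iodomethane, CI
Why: Williamson ether synthesis on the remaining chelated phenol under more forcing carbonate/DMF conditions; the acetal and the ester are stable to K2CO3.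

Step 3
Reactants: 3 methyl 2-methoxy-4-(methoxymethoxy)-6-methylbenzoate
Product: 5 methyl 2-methoxy-4-(methoxymethoxy)-6-(2-oxopropyl)benzoate, via benzylic lithium species 4 (not isolated)
Conditions: LiN(iPr)2, THF, −78 °C; then N-methoxy-N-methylacetamide, −78 → −40 °C; NH4Cl (aq)
Reagents that add atoms: N-methoxy-N-methylacetamide, CC(=O)N(C)OC
Why: Lateral lithiation of an ortho-toluate gives the resonance-stabilised benzylic anion 4, which is acylated by the N-methoxy-N-methyl amide (Weinreb ketone synthesis); the chelated tetrahedral adduct prevents over-addition and the low temperature suppresses self-condensation of the toluate.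

Step 4
Reactants: 5 methyl 2-methoxy-4-(methoxymethoxy)-6-(2-oxopropyl)benzoate
Product: 7 6-hydroxy-8-methoxy-3-methyl-1H-isochromen-1-one (6-hydroxy-8-methoxy-3-methylisocoumarin), via phenolic keto ester 6 (not isolated)
Conditions: HCl, MeOH, 50 °C; solvent exchange; then p-TsOH·H2O (cat.), PhMe, reflux with removal of MeOH
Reagents that add atoms: none
Why: Acid-catalysed acetal cleavage (formaldehyde trapped by methanol) frees the C6 phenol, and acid-catalysed enol lactonisation of the 2-(2-oxopropyl)benzoate with removal of methanol closes ring C; the aryl methyl ether is inert to these acids.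

Step 5
Reactants: 7 6-hydroxy-8-methoxy-3-methyl-1H-isochromen-1-one
Product: 8 6-hydroxy-8-methoxy-3-methyl-1-oxo-1H-isochromene-5-carbaldehyde
Conditions: MgCl2, Et3N, (CH2O)n, MeCN, reflux; then 1 M HCl
Reagents that add atoms: paraformaldehyde (as formaldehyde), C=O
Why: Magnesium-mediated ortho-formylation of a phenol (Casnati–Skattebøl reaction): the magnesium phenoxide delivers formaldehyde to an ortho carbon and a second formaldehyde oxidises the resulting benzylic alkoxide. Of the two ortho sites, C5 is para to the C8 methoxy group, whereas C7 is wedged between two oxygen substituents with the C8 O-methyl turned toward it by the peri carbonyl, so attack at C5 is expected.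

Step 6
Reactants: 8 6-hydroxy-8-methoxy-3-methyl-1-oxo-1H-isochromene-5-carbaldehyde
Product: 9 8-methoxy-3-methyl-1-oxo-6-[(triisopropylsilyl)oxy]-1H-isochromene-5-carbaldehyde
Conditions: TIPSOTf, 2,6-lutidine, CH2Cl2, 0 °C
Reagents that add atoms: triisopropylsilyl trifluoromethanesulfonate, CC(C)[Si](OS(=O)(=O)C(F)(F)F)(C(C)C)C(C)C
Why: Silylation of a chelated ortho-hydroxy aldehyde needs the reactive silyl triflate; the bulky triisopropylsilyl ether should resist the acetylide, the oxidant, heat and dilute acid of steps 7–10 and is slow to migrate between oxygens.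

Step 7
Reactants: 9 8-methoxy-3-methyl-1-oxo-6-[(triisopropylsilyl)oxy]-1H-isochromene-5-carbaldehyde; 10 3-methoxyprop-1-yne (methyl propargyl ether)
Product: 12 5-(1-hydroxy-4-methoxybut-2-yn-1-yl)-8-methoxy-3-methyl-6-[(triisopropylsilyl)oxy]-1H-isochromen-1-one (racemic), via lithium acetylide 11 (not isolated)
Conditions: 10, n-BuLi, THF, −78 °C; then 9, −78 °C; NH4Cl (aq) at −78 °C
Reagents that add atoms: none
Why: 1,2-Addition of a lithium acetylide to an aldehyde; at −78 °C the aldehyde is far more electrophilic than the conjugated, electron-rich lactone carbonyl. The carbinol stereocenter forms racemic and is removed in step 8.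

Step 8
Reactants: 12 5-(1-hydroxy-4-methoxybut-2-yn-1-yl)-8-methoxy-3-methyl-6-[(triisopropylsilyl)oxy]-1H-isochromen-1-one
Product: 13 5-(4-methoxybut-2-ynoyl)-8-methoxy-3-methyl-6-[(triisopropylsilyl)oxy]-1H-isochromen-1-one
Conditions: Dess–Martin periodinane, CH2Cl2, 0 °C → 25 °C
Reagents that add atoms: none
Why: Dess–Martin oxidation of a secondary benzylic propargylic alcohol to the ynone under neutral conditions that leave the silyl ether, the enol lactone and the propargylic ether alone.

Step 9
Reactants: 14 4,4-dimethoxybut-3-en-2-one
Product: 15 1,1-dimethoxy-3-(trimethylsilyloxy)buta-1,3-diene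
Conditions: TMSCl, Et3N, ZnCl2 (cat.), PhMe, 40 °C; filtration, distillation
Reagents that add atoms: chlorotrimethylsilane, C[Si](C)(C)Cl
Why: Silyl enol ether formation at the only enolisable position (the methyl ketone) of a vinylogous ester, the standard entry to 2-silyloxy dienes; the diene is moisture-sensitive and is used directly after distillation.

Step 10
Reactants: 13 5-(4-methoxybut-2-ynoyl)-8-methoxy-3-methyl-6-[(triisopropylsilyl)oxy]-1H-isochromen-1-one; 15 1,1-dimethoxy-3-(trimethylsilyloxy)buta-1,3-diene
Product: 18 5-[4-hydroxy-2-methoxy-6-(methoxymethyl)benzoyl]-8-methoxy-3-methyl-6-[(triisopropylsilyl)oxy]-1H-isochromen-1-one, via cyclohexadiene cycloadduct 16 (not isolated), via aryl trimethylsilyl ether 17 (not isolated)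
Conditions: 15 (3 equiv), PhMe, 25 → 80 °C; then 0.5 M HCl, THF, 25 °C
Reagents that add atoms: none
Why: Normal-demand Diels–Alder reaction between the electron-rich diene 15 and the ynone of 13, expected to be strongly asynchronous: the unsubstituted CH2 terminus of the silyl enol ether (largest HOMO coefficient) bonds to the ynone β-carbon (largest LUMO coefficient, future C2' with CH2OMe), and the ketene acetal carbon then bonds to the α-carbon (future C1'). Ring A thus closes by an intermolecular [4+2] cycloaddition, four carbons from 15 and two from the alkyne, giving the cyclohexa-1,4-diene 16. 16 carries a ketal carbon para to a ring CH2 that is vinylogously acidified by the ketone, so 1,4-elimination of methanol aromatises it to 17; the dilute acid of the work-up completes this and hydrolyses the labile aryl trimethylsilyl ether to the C4' phenol of 18, while the hindered triisopropylsilyl ether at C6 should stay. The closest known reaction type is the Diels–Alder benzannulation of 1,1-dialkoxy-3-silyloxybuta-1,3-dienes with alkynones and alkynoates, which gives resorcinol monoethers after loss of alcohol. No stereocenter is formed. The selectivity needed is regiochemical (OMe at C6' next to the acyl-bearing C1', CH2OMe at C2', OH at C4'); it is secured by the matched polarisation of the two partners and supported by sterics, since the small CH2 terminus meets the substituted β-carbon first. Chemoselectivity is secured by the substrate: the ynone is its only strongly electron-poor π bond (the enol lactone alkene of ring C is a poor dienophile), and the C6 silyl ether keeps the ortho oxygen from adding to the triple bond.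

Step 11
Reactants: 18 5-[4-hydroxy-2-methoxy-6-(methoxymethyl)benzoyl]-8-methoxy-3-methyl-6-[(triisopropylsilyl)oxy]-1H-isochromen-1-one
Product: 19 6-hydroxy-5-[4-hydroxy-2-methoxy-6-(methoxymethyl)benzoyl]-8-methoxy-3-methyl-1H-isochromen-1-one
Conditions: TBAF, AcOH, THF, 0 °C
Reagents that add atoms: none
Why: Fluoride-induced cleavage of the aryl silyl ether, driven by the strong Si–F bond; acetic acid buffers the phenoxide so that the enol lactone and the ortho-hydroxy ortho'-methoxy benzophenone are not exposed to strong base.

Step 12
Reactants: 19 6-hydroxy-5-[4-hydroxy-2-methoxy-6-(methoxymethyl)benzoyl]-8-methoxy-3-methyl-1H-isochromen-1-one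
Product: 23 6-hydroxy-5-{[4-hydroxy-2-methoxy-6-(methoxymethyl)phenyl]methyl}-8-methoxy-3-methyl-1H-isochromen-1-one, via bis(ethyl carbonate) 20 (not isolated), via ortho-quinone methide 21 (not isolated), via ring A ethyl carbonate 22 (not isolated)
Conditions: ClCO2Et, Et3N, THF, 0 °C; filtration; filtrate into NaBH4, THF/H2O, 0 → 25 °C; then 1 M NaOH, 0 °C; 1 M HCl to pH 3
Reagents that add atoms: none
Why: Reductive deoxygenation of an ortho-hydroxyaryl ketone through its aryl ethyl carbonate: borohydride reduces the ketone of 20, the alkoxide takes over the neighbouring carbonate group, and the C6 phenoxide expels ethyl carbonate to give ortho-quinone methide 21, which borohydride reduces at the exocyclic carbon to the CH2 of 22. Brief hydroxide treatment removes the ring A carbonate and acidification re-closes any opened lactone; the C6 phenoxide formed on carbonate transfer deactivates the lactone carbonyl toward hydride.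

## Compound list

1 | methyl 2,4-dihydroxy-6-methylbenzoate (methyl orsellinate) | COC(=O)c1c(C)cc(O)cc1O | starting material
2 | methyl 2-hydroxy-4-(methoxymethoxy)-6-methylbenzoate | COCOc1cc(C)c(C(=O)OC)c(O)c1 | intermediate
3 | methyl 2-methoxy-4-(methoxymethoxy)-6-methylbenzoate | COCOc1cc(C)c(C(=O)OC)c(OC)c1 | intermediate
4 | {[3-methoxy-2-(methoxycarbonyl)-5-(methoxymethoxy)phenyl]methyl}lithium | [Li]Cc1cc(OCOC)cc(OC)c1C(=O)OC | intermediate (not isolated)
5 | methyl 2-methoxy-4-(methoxymethoxy)-6-(2-oxopropyl)benzoate | COCOc1cc(CC(C)=O)c(C(=O)OC)c(OC)c1 | intermediate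
6 | methyl 4-hydroxy-2-methoxy-6-(2-oxopropyl)benzoate | COC(=O)c1c(CC(C)=O)cc(O)cc1OC | intermediate (not isolated)
7 | 6-hydroxy-8-methoxy-3-methyl-1H-isochromen-1-one | COc1cc(O)cc2cc(C)oc(=O)c12 | intermediate
8 | 6-hydroxy-8-methoxy-3-methyl-1-oxo-1H-isochromene-5-carbaldehyde | COc1cc(O)c(C=O)c2cc(C)oc(=O)c12 | intermediate
9 | 8-methoxy-3-methyl-1-oxo-6-[(triisopropylsilyl)oxy]-1H-isochromene-5-carbaldehyde | COc1cc(O[Si](C(C)C)(C(C)C)C(C)C)c(C=O)c2cc(C)oc(=O)c12 | intermediate
10 | 3-methoxyprop-1-yne (methyl propargyl ether) | COCC#C | starting material
11 | (3-methoxyprop-1-yn-1-yl)lithium | [Li]C#CCOC | intermediate (not isolated)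
12 | 5-(1-hydroxy-4-methoxybut-2-yn-1-yl)-8-methoxy-3-methyl-6-[(triisopropylsilyl)oxy]-1H-isochromen-1-one (racemic) | COCC#CC(O)c1c(O[Si](C(C)C)(C(C)C)C(C)C)cc(OC)c2c(=O)oc(C)cc12 | intermediate
13 | 5-(4-methoxybut-2-ynoyl)-8-methoxy-3-methyl-6-[(triisopropylsilyl)oxy]-1H-isochromen-1-one | COCC#CC(=O)c1c(O[Si](C(C)C)(C(C)C)C(C)C)cc(OC)c2c(=O)oc(C)cc12 | intermediate
14 | 4,4-dimethoxybut-3-en-2-one | CC(=O)C=C(OC)OC | starting material
15 | 1,1-dimethoxy-3-(trimethylsilyloxy)buta-1,3-diene | COC(OC)=CC(=C)O[Si](C)(C)C | intermediate
16 | 5-{[6,6-dimethoxy-2-(methoxymethyl)-4-(trimethylsilyloxy)cyclohexa-1,4-dien-1-yl]carbonyl}-8-methoxy-3-methyl-6-[(triisopropylsilyl)oxy]-1H-isochromen-1-one | COCC1=C(C(=O)c2c(O[Si](C(C)C)(C(C)C)C(C)C)cc(OC)c3c(=O)oc(C)cc23)C(OC)(OC)C=C(O[Si](C)(C)C)C1 | intermediate (not isolated)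
17 | 8-methoxy-5-[2-methoxy-6-(methoxymethyl)-4-(trimethylsilyloxy)benzoyl]-3-methyl-6-[(triisopropylsilyl)oxy]-1H-isochromen-1-one | COCc1cc(O[Si](C)(C)C)cc(OC)c1C(=O)c1c(O[Si](C(C)C)(C(C)C)C(C)C)cc(OC)c2c(=O)oc(C)cc12 | intermediate (not isolated)
18 | 5-[4-hydroxy-2-methoxy-6-(methoxymethyl)benzoyl]-8-methoxy-3-methyl-6-[(triisopropylsilyl)oxy]-1H-isochromen-1-one | COCc1cc(O)cc(OC)c1C(=O)c1c(O[Si](C(C)C)(C(C)C)C(C)C)cc(OC)c2c(=O)oc(C)cc12 | intermediate
19 | 6-hydroxy-5-[4-hydroxy-2-methoxy-6-(methoxymethyl)benzoyl]-8-methoxy-3-methyl-1H-isochromen-1-one | COCc1cc(O)cc(OC)c1C(=O)c1c(O)cc(OC)c2c(=O)oc(C)cc12 | intermediate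
20 | 4-{[6-(ethoxycarbonyloxy)-8-methoxy-3-methyl-1-oxo-1H-isochromen-5-yl]carbonyl}-3-methoxy-5-(methoxymethyl)phenyl ethyl carbonate | CCOC(=O)Oc1cc(COC)c(C(=O)c2c(OC(=O)OCC)cc(OC)c3c(=O)oc(C)cc23)c(OC)c1 | intermediate (not isolated)
21 | ethyl 3-methoxy-4-[(8-methoxy-3-methyl-1,6-dioxo-1H-isochromen-5(6H)-ylidene)methyl]-5-(methoxymethyl)phenyl carbonate (alkene geometry undefined, transient) | CCOC(=O)Oc1cc(COC)c(C=C2C(=O)C=C(OC)C3=C2C=C(C)OC3=O)c(OC)c1 | intermediate (not isolated)
22 | ethyl 4-[(6-hydroxy-8-methoxy-3-methyl-1-oxo-1H-isochromen-5-yl)methyl]-3-methoxy-5-(methoxymethyl)phenyl carbonate | CCOC(=O)Oc1cc(COC)c(Cc2c(O)cc(OC)c3c(=O)oc(C)cc23)c(OC)c1 | intermediate (not isolated)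
23 | 6-hydroxy-5-{[4-hydroxy-2-methoxy-6-(methoxymethyl)phenyl]methyl}-8-methoxy-3-methyl-1H-isochromen-1-one | COCc1cc(O)cc(OC)c1Cc1c(O)cc(OC)c2c(=O)oc(C)cc12 | target

## Step count and least certain steps

Total: 12 steps. Longest linear sequence: 11 steps (steps 1–8 and 10–12 from 1); step 9 is the one-step branch to diene 15.

**Step 10 (key step).** After the first C–C bond has formed at the β-carbon, closure onto the α-carbon may be slow, because that carbon sits next to a twisted, doubly ortho-substituted aroyl group; silyl transfer and open-chain conjugate addition could then take over. The internal ynone may also react so slowly that the heat- and moisture-sensitive diene decomposes first. The fallback makes ring A from an arene and forms the bridge bond by aryl-metal addition; it sets out from 9 and returns at 19. Methyl 3-hydroxy-5-methoxybenzoate F1 (purchased) would be silylated (TIPSCl, imidazole, DMF) to methyl 3-methoxy-5-[(triisopropylsilyl)oxy]benzoate F2, reduced (LiAlH4, THF, 0 °C) to {3-methoxy-5-[(triisopropylsilyl)oxy]phenyl}methanol F3, and O-methylated (NaH, MeI, THF, 0 °C) to triisopropyl[3-methoxy-5-(methoxymethyl)phenoxy]silane F4. Directed ortho-lithiation (n-BuLi, TMEDA, Et2O, 0 °C) should occur between the methoxy and methoxymethyl groups, the only position flanked by two coordinating groups and remote from the bulky silyl ether, giving {2-methoxy-6-(methoxymethyl)-4-[(triisopropylsilyl)oxy]phenyl}lithium F5. Addition to 9 at −78 °C should give the racemic diaryl carbinol 5-(hydroxy{2-methoxy-6-(methoxymethyl)-4-[(triisopropylsilyl)oxy]phenyl}methyl)-8-methoxy-3-methyl-6-[(triisopropylsilyl)oxy]-1H-isochromen-1-one F6. Dess–Martin oxidation should give the bis(silyl ether) ketone 8-methoxy-5-{2-methoxy-6-(methoxymethyl)-4-[(triisopropylsilyl)oxy]benzoyl}-3-methyl-6-[(triisopropylsilyl)oxy]-1H-isochromen-1-one F7, and TBAF/AcOH should remove both silyl groups to give 19, from which step 12 proceeds unchanged.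

**Step 5.** Formylation may show poor site selectivity between C5 and C7, and the phenoxide, conjugated to the lactone carbonyl, may react sluggishly. The fallback fixes the site with a halogen at the benzoate stage, where substitution next to the methyl group and away from the position between two alkoxy groups has close analogy, and replaces electrophilic formylation by a catalytic carbonylation; it sets out from 3 and returns at 9. NBS in MeCN at 0 °C should give methyl 3-bromo-6-methoxy-4-(methoxymethoxy)-2-methylbenzoate F8. Under the conditions of step 3 its benzylic lithium species {[2-bromo-5-methoxy-6-(methoxycarbonyl)-3-(methoxymethoxy)phenyl]methyl}lithium F9 should be acylated to methyl 3-bromo-6-methoxy-4-(methoxymethoxy)-2-(2-oxopropyl)benzoate F10; the bromide has no ortho hydrogen, so aryne formation is excluded. Under the conditions of step 4 this should pass through methyl 3-bromo-4-hydroxy-6-methoxy-2-(2-oxopropyl)benzoate F11 to 5-bromo-6-hydroxy-8-methoxy-3-methyl-1H-isochromen-1-one F12. Silylation as in step 6 should give 5-bromo-8-methoxy-3-methyl-6-[(triisopropylsilyl)oxy]-1H-isochromen-1-one F13, and palladium-catalysed formylation with synthesis gas (Pd(OAc)2, di(1-adamantyl)-n-butylphosphine, TMEDA, CO/H2, PhMe, 100 °C) should give 9.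

**Step 12.** Hydride addition to the ketone, which is flanked by four ortho substituents, may be slow; hydrolysis of the C6 carbonate back to 19 or hydride attack on the lactone could then compete. The fallback is ionic hydrogenation instead of the quinone methide pathway; it sets out from 19 and ends directly at 23 without any new isolated compound (Et3SiH, CF3CO2H, CH2Cl2, 0 → 25 °C). The ketone is protonated and takes hydride from silicon; the diarylcarbinol ionises to a cation stabilised by the para hydroxyl of ring A and the ortho hydroxyl of ring B, and a second hydride transfer gives the CH2. The CH2OMe group is meta to both oxygen substituents of ring A and should not ionise, and the enol lactone, whose ring oxygen is acylated, should resist protonation.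

**Step 7.** The acetylide may attack the lactone carbonyl in competition with the aldehyde, and the silyl group may shift from the C6 oxygen to the new alkoxide, which would free the phenol. The fallback replaces carbonyl addition by an acyl–alkyne coupling and needs no strongly basic nucleophile; it sets out from 9 and returns at 13. Pinnick oxidation (NaClO2, NaH2PO4, 2-methylbut-2-ene, t-BuOH/H2O) should give 8-methoxy-3-methyl-1-oxo-6-[(triisopropylsilyl)oxy]-1H-isochromene-5-carboxylic acid F14. Oxalyl chloride with catalytic DMF in CH2Cl2 should give 8-methoxy-3-methyl-1-oxo-6-[(triisopropylsilyl)oxy]-1H-isochromene-5-carbonyl chloride F15, and acyl Sonogashira coupling with 10 (PdCl2(PPh3)2, CuI, Et3N, THF, 25 °C) should give 13.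

## Further compounds

F1 | step 10 | methyl 3-hydroxy-5-methoxybenzoate (purchased) | COC(=O)c1cc(O)cc(OC)c1
F2 | step 10 | methyl 3-methoxy-5-[(triisopropylsilyl)oxy]benzoate | COC(=O)c1cc(OC)cc(O[Si](C(C)C)(C(C)C)C(C)C)c1
F3 | step 10 | {3-methoxy-5-[(triisopropylsilyl)oxy]phenyl}methanol | COc1cc(CO)cc(O[Si](C(C)C)(C(C)C)C(C)C)c1
F4 | step 10 | triisopropyl[3-methoxy-5-(methoxymethyl)phenoxy]silane | COCc1cc(OC)cc(O[Si](C(C)C)(C(C)C)C(C)C)c1
F5 | step 10 | {2-methoxy-6-(methoxymethyl)-4-[(triisopropylsilyl)oxy]phenyl}lithium | [Li]c1c(COC)cc(O[Si](C(C)C)(C(C)C)C(C)C)cc1OC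
F6 | step 10 | 5-(hydroxy{2-methoxy-6-(methoxymethyl)-4-[(triisopropylsilyl)oxy]phenyl}methyl)-8-methoxy-3-methyl-6-[(triisopropylsilyl)oxy]-1H-isochromen-1-one (racemic) | COCc1cc(O[Si](C(C)C)(C(C)C)C(C)C)cc(OC)c1C(O)c1c(O[Si](C(C)C)(C(C)C)C(C)C)cc(OC)c2c(=O)oc(C)cc12
F7 | step 10 | 8-methoxy-5-{2-methoxy-6-(methoxymethyl)-4-[(triisopropylsilyl)oxy]benzoyl}-3-methyl-6-[(triisopropylsilyl)oxy]-1H-isochromen-1-one | COCc1cc(O[Si](C(C)C)(C(C)C)C(C)C)cc(OC)c1C(=O)c1c(O[Si](C(C)C)(C(C)C)C(C)C)cc(OC)c2c(=O)oc(C)cc12
F8 | step 5 | methyl 3-bromo-6-methoxy-4-(methoxymethoxy)-2-methylbenzoate | COCOc1cc(OC)c(C(=O)OC)c(C)c1Br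
F9 | step 5 | {[2-bromo-5-methoxy-6-(methoxycarbonyl)-3-(methoxymethoxy)phenyl]methyl}lithium | [Li]Cc1c(Br)c(OCOC)cc(OC)c1C(=O)OC
F10 | step 5 | methyl 3-bromo-6-methoxy-4-(methoxymethoxy)-2-(2-oxopropyl)benzoate | COCOc1cc(OC)c(C(=O)OC)c(CC(C)=O)c1Br
F11 | step 5 | methyl 3-bromo-4-hydroxy-6-methoxy-2-(2-oxopropyl)benzoate | COC(=O)c1c(CC(C)=O)c(Br)c(O)cc1OC
F12 | step 5 | 5-bromo-6-hydroxy-8-methoxy-3-methyl-1H-isochromen-1-one | COc1cc(O)c(Br)c2cc(C)oc(=O)c12
F13 | step 5 | 5-bromo-8-methoxy-3-methyl-6-[(triisopropylsilyl)oxy]-1H-isochromen-1-one | COc1cc(O[Si](C(C)C)(C(C)C)C(C)C)c(Br)c2cc(C)oc(=O)c12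
F0 | step 12 | none | none
F14 | step 7 | 8-methoxy-3-methyl-1-oxo-6-[(triisopropylsilyl)oxy]-1H-isochromene-5-carboxylic acid | COc1cc(O[Si](C(C)C)(C(C)C)C(C)C)c(C(=O)O)c2cc(C)oc(=O)c12
F15 | step 7 | 8-methoxy-3-methyl-1-oxo-6-[(triisopropylsilyl)oxy]-1H-isochromene-5-carbonyl chloride | COc1cc(O[Si](C(C)C)(C(C)C)C(C)C)c(C(Cl)=O)c2cc(C)oc(=O)c12
A1 | alternative 1 | 6-methoxy-4-(methoxymethoxy)-3-{[2-methoxy-4-(methoxymethoxy)-6-(methoxymethyl)phenyl]methyl}-2-(trimethylsilyl)phenyl trifluoromethanesulfonate | COCOc1cc(OC)c(OS(=O)(=O)C(F)(F)F)c([Si](C)(C)C)c1Cc1c(COC)cc(OCOC)cc1OC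
A2 | alternative 1 | dimethyl malonate | COC(=O)CC(=O)OC
A3 | alternative 1 | methyl 6-methoxy-2-(2-methoxy-2-oxoethyl)-4-(methoxymethoxy)-3-{[2-methoxy-4-(methoxymethoxy)-6-(methoxymethyl)phenyl]methyl}benzoate | COCOc1cc(OC)c(C(=O)OC)c(CC(=O)OC)c1Cc1c(COC)cc(OCOC)cc1OC
A4 | alternative 2 | 6-[3-({2-methoxy-6-(methoxymethyl)-4-[(triisopropylsilyl)oxy]phenyl}methyl)-5-(2-methyl-1,3-dioxolan-2-yl)-2,4-dioxopentyl]-2,2-dimethyl-4H-1,3-dioxin-4-one (racemic, enolisable) | CC1(C)OC(=O)C=C(CC(=O)C(Cc2c(COC)cc(O[Si](C(C)C)(C(C)C)C(C)C)cc2OC)C(=O)CC2(C)OCCO2)O1
A5 | alternative 2 | 7-hydroxy-6-({2-methoxy-6-(methoxymethyl)-4-[(triisopropylsilyl)oxy]phenyl}methyl)-2,2-dimethyl-5-[(2-methyl-1,3-dioxolan-2-yl)methyl]-4H-1,3-benzodioxin-4-one | CC1(C)OC(=O)c2c(O1)cc(O)c(Cc3c(COC)cc(O[Si](C(C)C)(C(C)C)C(C)C)cc3OC)c2CC2(C)OCCO2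
A6 | alternative 3 | 4-methoxy-7-methyl-2H,5H-pyrano[4,3-b]pyran-2,5-dione | COc1cc(=O)oc2cc(C)oc(=O)c12
A7 | alternative 3 | triisopropyl[(3-{2-methoxy-6-(methoxymethyl)-4-[(triisopropylsilyl)oxy]phenyl}prop-1-yn-1-yl)oxy]silane | COCc1cc(O[Si](C(C)C)(C(C)C)C(C)C)cc(OC)c1CC#CO[Si](C(C)C)(C(C)C)C(C)C
A8 | alternative 3 | 8-methoxy-5-({2-methoxy-6-(methoxymethyl)-4-[(triisopropylsilyl)oxy]phenyl}methyl)-3-methyl-6-[(triisopropylsilyl)oxy]-1H-isochromen-1-one | COCc1cc(O[Si](C(C)C)(C(C)C)C(C)C)cc(OC)c1Cc1c(O[Si](C(C)C)(C(C)C)C(C)C)cc(OC)c2c(=O)oc(C)cc12
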